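**Remark on locants.** Shikimate locants are used throughout: C7 is the exocyclic carbon and On is the oxygen on Cn, so the target is (1S,2S,3R,4S) with C5=C6. β is the ring face that carries O4 in the target and α the opposite face, so (−)-shikimic acid is 3β,4β,5α.

## The problem

The target is a monocyclic cyclohexene with no ring fusion to lean on. Its difficulty lies in four contiguous oxygenated stereocentres, C1 to C4, of which C1 is a tetrasubstituted carbinol that also carries the C7 benzoyloxymethyl arm. O1, O2 and O4 lie on the β face and O3 on the α face, so O1/O2 are cis while O2/O3 and O3/O4 are trans. Five oxygens have to be told apart: benzoates belong on O7 and O3 only, and the O3 benzoate sits between free hydroxyls on C2 and C4, so any basic step late in the route invites acyl migration. The C5=C6 alkene makes both the C1 and the C4 carbinol allylic, which forbids strong acid at the end and requires that the alkene be introduced regiospecifically, away from C4. One purchased stereocentre can control the rest: with C4 fixed, C3 can be set by inversion next to it, and an allylic oxygen on C3 can then steer a cis-dihydroxylation that creates C1 and C2 together. The enabling feature is that C7, C1 to C6 and O3, O4, O5 of the target coincide with the skeleton of (−)-shikimic acid 1: its carboxyl carbon is C7, its ring alkene C1=C2 lies exactly where the cis-diol is needed, and O4 already has the right configuration. O3 is allylic and of the wrong configuration, so it can be inverted in the step that attaches its benzoate, and O5 is trans to O4 and can leave to create C5=C6.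

## Retrosynthesis

**17 to 16.** The last bond cut is O4–Si. Keeping O4 as a triethylsilyl ether until the end means the O3 benzoate never has a free neighbour on C4 during the nucleophilic and oxidative steps. The only final operation is then a mild desilylation, which must not move a benzoate or ionise an allylic alcohol.

**16 to 14 (through 15).** The C5=C6 π bond is traced back to a C5–Se bond and a hydrogen on C6. Base-induced anti-elimination of a C5 sulfonate would need the leaving group axial in a chair that stacks three substituents syn-axially. Dehydration of a C5 alcohol offers no regiocontrol. A selenoxide 15 needs a cis β-hydrogen; with selenium β on C5 the hydrogen on C4 is trans, so only H6 can be reached. The forward step asks for oxidation at selenium only.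

**14 to 13.** The C5–Se bond is cut to the 5α-mesylate 13, which has the natural shikimate configuration at C5. Displacement with inversion delivers the 5β-selenide that the elimination requires. The forward reaction is an SN2 at a hindered secondary carbon and needs a soft, weakly basic nucleophile.

**13 to 11 (key disconnection, through 12).** C1–O1 and C2–O2 are cut together, back to the C1=C2 alkene of 11. A cis-diol containing the quaternary carbinol maps directly onto OsO4 addition through the osmate ester 12; epoxide opening would give the trans-diol. Placing this step before C5=C6 exists removes any competition between alkenes. Placing it after the C3 inversion lets the 3α-benzoate serve as the control element. Two stereocentres, including the hardest one, disappear, and 11 has three stereocentres that all trace to shikimate. The forward step must add from the β face.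

**11 to 10 to 9 + 7.** After removal of the silyl group, the C3–O bond of the secondary benzoate is cut. Because this bond must be formed with inversion, a Mitsunobu reaction of the 3β,4β-diol 9 with benzoic acid 7 installs the ester and sets the configuration in one event. Oxidation and reduction at C3 followed by acylation would be longer and stereochemically less certain. The forward reaction must engage the allylic O3 and leave O4 alone.

**9 to 8 to 6 + 7.** The acetonide is put back on O3/O4 and the O7 ester is cut to the primary allylic alcohol 6 and a second molecule of benzoic acid 7. Acylating at the acetonide stage, where O7 is the only free hydroxyl, places the first benzoate without any sorting of hydroxyls. Each benzoate thus comes from its own molecule of 7 in its own step.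

**6 to 5 to 3 + 4, 3 to 2 to 1.** The C7 oxidation level is adjusted by reduction of ester 5 while O3 and O4 are masked. Mesylation with methanesulfonyl chloride 4 marks O5, the only free hydroxyl of acetonide 3. Compound 3 comes from methyl shikimate 2 and thus from (−)-shikimic acid 1 by two standard operations.

## Roads not taken

**Alternative 1:** The ring would be cut at C1–C2 and C3–C4. 3-Hydroxy-2-pyrone A1 (supplying C7, C1, C6, C5, C4 and O4) and (E)-4-benzoyloxybut-3-en-2-one A2 (supplying C2 and C3) would combine in a base-catalysed Diels–Alder reaction under a cinchona-derived catalyst to give the bridged lactone A3.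

- Merits: this road is clearly superior in convergence. One catalytic asymmetric step from two achiral components builds the carbocycle, the quaternary carbinol, the C3 benzoate and the C5=C6 alkene, and no substitution at a hindered ring carbon is needed.
- Weak points:
  - The lactone bridge ties C7 and O4 to the same ring face, whereas the target has C7 α and O4 β. A3 therefore leads to the C4 epimer, and an allylic inversion next to the O3 benzoate has to follow.
  - The acetyl group on C2 must become O2 by Baeyer–Villiger oxidation in the presence of a strained alkene.
  - The lactone carbonyl C7 must be reduced to CH2OH without touching the benzoate.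
  - A2 is a vinylogous anhydride, a deactivated and addition–elimination-prone acceptor.
- Comparison: against the shorter ring construction, the chosen plan offers stereocentres that are all inherited or set by stereospecific events, no carbonyl manipulation after the fourth step, and benzoates placed one at a time on hydroxyls that are singled out beforehand.

**Alternative 2:** The C2–O bond would be formed on the achiral para-quinol A4, which already carries the C7 benzoate. Phenylboronic acid A5 would form a hemiester on O1, and its B–OH would add to the enone carbon C2 under a chiral amine–thiourea catalyst. This desymmetrises the dienone and gives the cis-fused boronate A6.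

- Merits: it is the shortest road and is better than the chosen plan in step count. C1 and C2 arise cis by the tether, and C5=C6 is present from the start.
- Weak points:
  - C3 arrives as a methylene group and C4 as a ketone. Oxygenation at C3 needs an enolate that is β to the C2–O bond, so retro-oxa-Michael reversion towards the dienone A4 threatens the new stereocentres.
  - The face of oxygenation at C3 and of the later ketone reduction at C4 rests on substrate control that is less secure.
  - The benzoate has to be placed on O3 in the presence of O2 and O4.
- Comparison: the chosen plan sets against the brevity a C4 centre taken from the pool, a C3 centre set by SN2 inversion with the benzoate attached, and no base-labile β-alkoxy ketone.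

**Alternative 3:** The C1–C2 bond would be formed by reductive cyclisation of the (Z)-enynal A7, whose two oxygenated stereocentres would come from the chiral pool. A zerovalent nickel catalyst, Ni(cod)2 with an N-heterocyclic carbene, and triethylsilane A8 would couple the C2 aldehyde with alkyne carbon C1 and give the methylenecyclohexene A9 with O2 already silylated.

- Merits: ring closure, the C2 stereocentre and O2 protection come in one step, and C5=C6 is present from the start, which is better than a late substitution at C5.
- Weak points:
  - The α-benzoyloxy aldehyde A7 is prone to epimerisation, and the 2,3-trans outcome depends on 1,2-induction.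
  - Assembly of A7 takes many steps.
  - A9 is a conjugated diene. The exocyclic C1=C7 bond must be dihydroxylated in preference to C5=C6 and from the β face, so the quaternary centre C1 would be set last and with the least control.
- Comparison: the chosen plan creates C1 and C2 together on a substrate with a single alkene and a defined allylic control element, at the price of a longer linear sequence.

Key step: step 9

## Route

Step 1
Reactants: 1 (−)-shikimic acid
Product: 2 methyl shikimate
Conditions: MeOH, CSA (cat.), reflux
Reagents that add atoms: methanol, CO
Why: Fischer esterification with methanol as solvent; no stereocentre is touched.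

Step 2
Reactants: 2 methyl shikimate
Product: 3 methyl 3,4-O-isopropylideneshikimate
Conditions: Me2C(OMe)2, TsOH·H2O (cat.), acetone, rt
Reagents that add atoms: 2,2-dimethoxypropane, COC(C)(C)OC
Why: Acid-catalysed acetal exchange; only the cis-3β,4β-diol can close a strain-free cis-fused dioxolane, so the trans-placed 5α-hydroxyl remains as the single free alcohol.

Step 3
Reactants: 3 methyl 3,4-O-isopropylideneshikimate; 4 methanesulfonyl chloride
Product: 5 methyl 3,4-O-isopropylidene-5-O-methanesulfonylshikimate
Conditions: Et3N, CH2Cl2, 0 °C
Reagents that add atoms: none
Why: Sulfonylation of the only free hydroxyl forms an O–S bond, so C5 keeps its configuration; the mesylate protects O5 now and serves as leaving group later.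

Step 4
Reactants: 5 methyl 3,4-O-isopropylidene-5-O-methanesulfonylshikimate
Product: 6 3,4-O-isopropylidene-5-O-methanesulfonylshikimyl alcohol (C7 primary allylic alcohol)
Conditions: iBu2AlH (2.5 equiv), CH2Cl2, −78 °C; aq. KNaC4H4O6
Reagents that add atoms: none
Why: Low-temperature iBu2AlH 1,2-reduction of a conjugated ester to the primary allylic alcohol; secondary alkyl mesylates and acetonides do not react with this hydride at −78 °C.

Step 5
Reactants: 6 3,4-O-isopropylidene-5-O-methanesulfonylshikimyl alcohol; 7 benzoic acid
Product: 8 7-O-benzoyl-3,4-O-isopropylidene-5-O-methanesulfonylshikimyl alcohol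
Conditions: DCC, DMAP (cat.), CH2Cl2, 0 °C to rt
Reagents that add atoms: none
Why: Steglich esterification of the only free hydroxyl, the primary allylic O7, while O3 and O4 are still tied up in the acetonide, so the first benzoate is placed without any question of site; no stereocentre is touched.

Step 6
Reactants: 8 7-O-benzoyl-3,4-O-isopropylidene-5-O-methanesulfonylshikimyl alcohol
Product: 9 7-O-benzoyl-5-O-methanesulfonylshikimyl alcohol (3β-OH, 4β-OH, 5α-OMs)
Conditions: AcOH/H2O (4:1), 40 °C
Reagents that add atoms: none
Why: Acid hydrolysis of the isopropylidene acetal; the primary benzoate and the sulfonate are stable to aqueous acetic acid, and without base the freed 4β-hydroxyl cannot close onto C5 to an epoxide.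

Step 7
Reactants: 9 7-O-benzoyl-5-O-methanesulfonylshikimyl alcohol; 7 benzoic acid
Product: 10 3-epi-shikimyl alcohol 3,7-dibenzoate 5-methanesulfonate (3α-OBz, 4β-OH, 5α-OMs)
Conditions: PPh3, DIAD (1.3 equiv each), THF, 0 °C to rt
Reagents that add atoms: none
Why: Mitsunobu esterification: the allylic O3 is the more readily activated of the two secondary hydroxyls, and benzoate displaces the C3 oxyphosphonium group in an SN2 step that inverts C3 and sets the 3α-benzoate. O4 is not allylic, lies between the sulfonate and the reacting centre and is cis to O3 (no epoxide possible), so it should remain free.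

Step 8
Reactants: 10 3-epi-shikimyl alcohol 3,7-dibenzoate 5-methanesulfonate
Product: 11 4-O-triethylsilyl-3-epi-shikimyl alcohol 3,7-dibenzoate 5-methanesulfonate
Conditions: Et3SiOTf, 2,6-lutidine, CH2Cl2, −78 to 0 °C
Reagents that add atoms: triethylsilyl trifluoromethanesulfonate, CC[Si](CC)(CC)OS(=O)(=O)C(F)(F)F
Why: Silylation of a hindered secondary alcohol with a silyl triflate and a hindered pyridine base; the base is too weak to cause epoxide closure onto C5 or an O3-to-O4 benzoyl shift.

Step 9
Reactants: 11 4-O-triethylsilyl-3-epi-shikimyl alcohol 3,7-dibenzoate 5-methanesulfonate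
Product: 13 1α-benzoyloxymethyl-3α-benzoyloxy-5α-methanesulfonyloxy-4β-triethylsilyloxycyclohexane-1β,2β-diol, via cyclic osmate ester 12 (not isolated)
Conditions: OsO4 (5 mol%), NMO (2 equiv), acetone/H2O (5:1), rt; aq. Na2SO3
Reagents that add atoms: N-methylmorpholine N-oxide, C[N+]1([O-])CCOCC1; water, O
Why: OsO4 adds to the only alkene, C1=C2, in a concerted suprafacial [3+2] cycloaddition to give the osmate ester 12 (hexavalent osmium), which NMO reoxidises and water hydrolyses, so the C1–O and C2–O bonds form on one face. The closest known reaction type is the catalytic OsO4/NMO cis-dihydroxylation of cyclohexenes with an allylic oxygen substituent, shikimate derivatives included, which occurs anti to that substituent. No ring of the skeleton is closed; the five-membered osmate ring is transient and is opened again by hydrolysis. The cis relation of the new stereocentres C1 and C2 follows from the mechanism, and their absolute sense from the 3α-benzoate: the oxidant should approach the β face, away from the allylic C3–O bond, which places O1 and O2 β and the C7 arm α. The 5α-mesylate lies on the same α face and the 4β-silyl ether is equatorial and homoallylic, so neither should oppose this preference. Face selectivity is the only selectivity required because there is no second alkene; the near-neutral medium should keep the benzoates in place, and the mesylate and silyl ether are inert to the oxidant.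

Step 10
Reactants: 13 1α-benzoyloxymethyl-3α-benzoyloxy-5α-methanesulfonyloxy-4β-triethylsilyloxycyclohexane-1β,2β-diol
Product: 14 1α-benzoyloxymethyl-3α-benzoyloxy-5β-phenylselanyl-4β-triethylsilyloxycyclohexane-1β,2β-diol
Conditions: (PhSe)2, NaBH4, EtOH, 0 °C to rt; then 13, THF, 60 °C
Reagents that add atoms: diphenyl diselenide, c1ccc(cc1)[Se][Se]c1ccccc1
Why: SN2 displacement of a secondary mesylate by sodium benzeneselenolate, made in the flask by NaBH4 reduction of the diselenide; inversion at C5 gives the 5β-selenide. The selenolate is soft and weakly basic, so the diol, the benzoates and the silyl ether should be left alone.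

Step 11
Reactants: 14 1α-benzoyloxymethyl-3α-benzoyloxy-5β-phenylselanyl-4β-triethylsilyloxycyclohexane-1β,2β-diol
Product: 16 1α-benzoyloxymethyl-3α-benzoyloxy-4β-triethylsilyloxycyclohex-5-ene-1β,2β-diol, via 5β-selenoxide 15 (not isolated)
Conditions: 30% aq. H2O2, pyridine, THF, 0 °C to rt
Reagents that add atoms: none
Why: Oxidation of the selenide to selenoxide 15, then selenoxide syn-elimination at or below room temperature. The 5β-selenoxide has a cis β-hydrogen only on C6 because H4 is α, so the alkene can form only between C5 and C6; pyridine buffers the benzeneselenenic acid that is released and suppresses its re-addition to the new alkene.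

Step 12
Reactants: 16 1α-benzoyloxymethyl-3α-benzoyloxy-4β-triethylsilyloxycyclohex-5-ene-1β,2β-diol
Product: 17 1α-benzoyloxymethyl-3α-benzoyloxycyclohex-5-ene-1β,2β,4β-triol (target)
Conditions: HF·pyridine, pyridine, THF, 0 °C to rt
Reagents that add atoms: none
Why: Fluoride cleavage of the triethylsilyl ether under buffered, weakly acidic conditions, where neither benzoyl migration from O3 to O2 or O4 nor ionisation of the two allylic alcohols is expected; no stereocentre is touched.

## Compound list

1 | (−)-shikimic acid, (3R,4S,5R)-3,4,5-trihydroxycyclohex-1-ene-1-carboxylic acid | OC(=O)C1=C[C@@H](O)[C@@H](O)[C@H](O)C1 | starting material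
2 | methyl shikimate | COC(=O)C1=C[C@@H](O)[C@@H](O)[C@H](O)C1 | intermediate
3 | methyl 3,4-O-isopropylideneshikimate (cis-fused 3β,4β-acetonide, 5α-OH) | COC(=O)C1=C[C@@H](OC(C)(C)O2)[C@@H]2[C@H](O)C1 | intermediate
4 | methanesulfonyl chloride | CS(Cl)(=O)=O | starting material
5 | methyl 3,4-O-isopropylidene-5-O-methanesulfonylshikimate | COC(=O)C1=C[C@@H](OC(C)(C)O2)[C@@H]2[C@H](OS(C)(=O)=O)C1 | intermediate
6 | 3,4-O-isopropylidene-5-O-methanesulfonylshikimyl alcohol (C7 is CH2OH) | OCC1=C[C@@H](OC(C)(C)O2)[C@@H]2[C@H](OS(C)(=O)=O)C1 | intermediate
7 | benzoic acid | OC(=O)c1ccccc1 | starting material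
8 | 7-O-benzoyl-3,4-O-isopropylidene-5-O-methanesulfonylshikimyl alcohol | O=C(OCC1=C[C@@H](OC(C)(C)O2)[C@@H]2[C@H](OS(C)(=O)=O)C1)c1ccccc1 | intermediate
9 | 7-O-benzoyl-5-O-methanesulfonylshikimyl alcohol (3β-OH, 4β-OH, 5α-OMs) | O=C(OCC1=C[C@@H](O)[C@@H](O)[C@H](OS(C)(=O)=O)C1)c1ccccc1 | intermediate
10 | 3-epi-shikimyl alcohol 3,7-dibenzoate 5-methanesulfonate (3α-OBz, 4β-OH, 5α-OMs) | O=C(OCC1=C[C@H](OC(=O)c2ccccc2)[C@@H](O)[C@H](OS(C)(=O)=O)C1)c1ccccc1 | intermediate
11 | 4-O-triethylsilyl-3-epi-shikimyl alcohol 3,7-dibenzoate 5-methanesulfonate (3α-OBz, 4β-OSiEt3, 5α-OMs) | O=C(OCC1=C[C@H](OC(=O)c2ccccc2)[C@@H](O[Si](CC)(CC)CC)[C@H](OS(C)(=O)=O)C1)c1ccccc1 | intermediate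
12 | cyclic 1β,2β-dioxoosmate ester of diol 13 (hexavalent osmium), formed and consumed in step 9 | O=C(OC[C@@]12C[C@@H](OS(C)(=O)=O)[C@H](O[Si](CC)(CC)CC)[C@@H](OC(=O)c3ccccc3)[C@@H]1O[Os](=O)(=O)O2)c1ccccc1 | intermediate
13 | 1α-benzoyloxymethyl-3α-benzoyloxy-5α-methanesulfonyloxy-4β-triethylsilyloxycyclohexane-1β,2β-diol | O=C(OC[C@@]1(O)C[C@@H](OS(C)(=O)=O)[C@H](O[Si](CC)(CC)CC)[C@@H](OC(=O)c2ccccc2)[C@@H]1O)c1ccccc1 | intermediate
14 | 1α-benzoyloxymethyl-3α-benzoyloxy-5β-phenylselanyl-4β-triethylsilyloxycyclohexane-1β,2β-diol | O=C(OC[C@@]1(O)C[C@H]([Se]c2ccccc2)[C@H](O[Si](CC)(CC)CC)[C@@H](OC(=O)c2ccccc2)[C@@H]1O)c1ccccc1 | intermediate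
15 | 5β-phenylseleninyl analogue of 14 (selenoxide, both configurations at selenium), formed and consumed in step 11 | O=C(OC[C@@]1(O)C[C@H]([Se](=O)c2ccccc2)[C@H](O[Si](CC)(CC)CC)[C@@H](OC(=O)c2ccccc2)[C@@H]1O)c1ccccc1 | intermediate
16 | 1α-benzoyloxymethyl-3α-benzoyloxy-4β-triethylsilyloxycyclohex-5-ene-1β,2β-diol | O=C(OC[C@@]1(O)C=C[C@H](O[Si](CC)(CC)CC)[C@@H](OC(=O)c2ccccc2)[C@@H]1O)c1ccccc1 | intermediate
17 | 1α-benzoyloxymethyl-3α-benzoyloxycyclohex-5-ene-1β,2β,4β-triol, (1S,2S,3R,4S) | O=C(OC[C@@]1(O)C=C[C@H](O)[C@@H](OC(=O)c2ccccc2)[C@@H]1O)c1ccccc1 | target

**Total step count:** 12. **Longest linear sequence:** 12 steps (1 to 17).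

## Least certain steps

**Step 9 (key step).** The most likely failure is insufficient facial selectivity. In the all-equatorial half-chair of 11 the 3α-benzoate is pseudo-equatorial, so the preference for β attack rests on the anti relation to the allylic C–O bond and not on a strong steric shield. A second concern is slow turnover: the alkene carries two allylic benzoates and the tertiary osmate hydrolyses slowly, and long exposure to the amine oxide could let a benzoyl group move to the new hydroxyls.

Fallback: set out from 10, whose O4 is free, and use a hydrogen-bond-directed osmylation. Stoichiometric OsO4 with TMEDA in CH2Cl2 at −78 °C should be bound by the homoallylic 4β-hydroxyl and delivered to the β face, now reinforced by the anti relation to the 3α-benzoate. This gives the TMEDA-chelated osmate ester F1. Cleavage with aqueous Na2SO3 would release the 1β,2β,4β-triol 5α-mesylate F2. Silylation of F2 with Et3SiCl and imidazole in DMF at −20 °C should take place at O4, because O2 is neopentylic next to the quaternary C1 and O1 is tertiary. The route is rejoined at 13.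

**Step 10.** The most likely failure is a sluggish substitution. The mesylate is equatorial, C4 carries a bulky β-silyloxy group, and the nucleophile must enter along an axial path that is syn to the axial hydroxyl on C1. Forcing conditions could then cause ethanolysis or migration of a benzoate, or attack of O2 on C5.

Fallback: set out from 13 and replace substitution plus syn-elimination by a direct anti-elimination. The 1β,2β-diol is first protected with 2-methoxypropene and PPTS in CH2Cl2 as the 1,2-O-isopropylidene mesylate F3, so that no free hydroxyl meets the base. Heating F3 with DBU in toluene should remove the mesylate by E2. Only H6β can become antiperiplanar to the 5α-leaving group, since the hydrogen on C4 is cis to it. The product would be the 1,2-O-isopropylidene-4-O-triethylsilyl alkene F4. Treatment of F4 with AcOH/H2O (4:1) at 40 °C removes acetonide and silyl ether together and reaches the target 17 directly.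

**Step 7.** The most likely failure is imperfect site selectivity between O3 and O4. The cis-3,4-diol can form a cyclic dioxaphosphorane that opens at the wrong oxygen, and the activated allylic C3 can undergo elimination followed by easy aromatisation of the ring.

Fallback: set out from 9 and replace the Mitsunobu inversion by the opening of a cyclic sulfite. SOCl2 and Et3N in CH2Cl2 at 0 °C convert the cis-3,4-diol of 9 into the 3,4-cyclic sulfite F5. PhCO2Cs in DMF at 70 °C should open F5 by SN2 at the allylic carbon C3 with inversion, the known mode of opening of shikimate 3,4-cyclic sulfites by nucleophiles such as azide. This gives, as its caesium salt, the 3α-benzoate 4-O-hydrogen sulfite F6, which dilute H2SO4 in THF hydrolyses during work-up with loss of sulfur dioxide. The route is rejoined at 10.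

## Further compounds

F1 | step 9 | TMEDA adduct of the cyclic 1β,2β-dioxoosmate ester of triol F2 | CN(C)CCN(C)C.O=C(OC[C@@]12C[C@@H](OS(C)(=O)=O)[C@H](O)[C@@H](OC(=O)c3ccccc3)[C@@H]1O[Os](=O)(=O)O2)c1ccccc1
F2 | step 9 | 1α-benzoyloxymethyl-3α-benzoyloxy-5α-methanesulfonyloxycyclohexane-1β,2β,4β-triol | O=C(OC[C@@]1(O)C[C@@H](OS(C)(=O)=O)[C@H](O)[C@@H](OC(=O)c2ccccc2)[C@@H]1O)c1ccccc1
F3 | step 10 | 1,2-O-isopropylidene derivative of 13 | O=C(OC[C@@]12C[C@@H](OS(C)(=O)=O)[C@H](O[Si](CC)(CC)CC)[C@@H](OC(=O)c3ccccc3)[C@@H]1OC(C)(C)O2)c1ccccc1
F4 | step 10 | 1,2-O-isopropylidene derivative of 16 | O=C(OC[C@@]12C=C[C@H](O[Si](CC)(CC)CC)[C@@H](OC(=O)c3ccccc3)[C@@H]1OC(C)(C)O2)c1ccccc1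
F5 | step 7 | 7-O-benzoyl-5-O-methanesulfonylshikimyl alcohol 3,4-cyclic sulfite (both configurations at sulfur) | O=C(OCC1=C[C@@H](OS(=O)O2)[C@@H]2[C@H](OS(C)(=O)=O)C1)c1ccccc1
F6 | step 7 | 3-epi-shikimyl alcohol 3,7-dibenzoate 5-methanesulfonate 4-O-hydrogen sulfite | O=C(OCC1=C[C@H](OC(=O)c2ccccc2)[C@@H](OS(=O)O)[C@H](OS(C)(=O)=O)C1)c1ccccc1
A1 | alternative 1 | 3-hydroxy-2H-pyran-2-one | O=C1OC=CC=C1O
A2 | alternative 1 | (E)-4-benzoyloxybut-3-en-2-one | CC(=O)/C=C/OC(=O)c1ccccc1
A3 | alternative 1 | 8-acetyl-4-hydroxy-3-oxo-2-oxabicyclo[2.2.2]oct-5-en-7-yl benzoate | O=C1O[C@@H]2C=C[C@@]1(O)[C@@H](C(C)=O)[C@@H]2OC(=O)c1ccccc1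
A4 | alternative 2 | (1-hydroxy-4-oxocyclohexa-2,5-dien-1-yl)methyl benzoate | O=C1C=CC(O)(COC(=O)c2ccccc2)C=C1
A5 | alternative 2 | phenylboronic acid | OB(O)c1ccccc1
A6 | alternative 2 | cis-fused phenylboronate of the C1/C2 diol enone | O=C(OC[C@@]1(OB(c3ccccc3)O2)C=CC(=O)C[C@@H]12)c1ccccc1
A7 | alternative 3 | (Z)-2-benzoyloxy-3-(tert-butyldimethylsilyloxy)hept-4-en-6-ynal, configured at its two stereocentres as C3 and C4 of the target | O=C[C@H](OC(=O)c1ccccc1)[C@@H](O[Si](C)(C)C(C)(C)C)/C=C\C#C
A8 | alternative 3 | triethylsilane | CC[SiH](CC)CC
A9 | alternative 3 | 6-methylenecyclohex-4-ene with O2 triethylsilyl ether, O3 benzoate and O4 tert-butyldimethylsilyl ether | C=C1C=C[C@H](O[Si](C)(C)C(C)(C)C)[C@@H](OC(=O)c2ccccc2)[C@@H]1O[Si](CC)(CC)CC
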